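Everything rests on cutting ring C of the chromone at the three bonds around its C4 carbonyl and ring oxygen: C4a–C4, C4–C3 and O1–C2. That leaves a ring A o-iodophenol (stored as its acetate), carbon monoxide as C4, and a ring B terminal arylacetylene that already carries the benzyl-protected 4-hydroxy-2-pyrone on its benzylic CH2. One palladium-catalysed carbonylative alkynylation with amine-mediated 6-endo closure unites the three pieces and builds ring C, and the bond next to the doubly ortho-substituted ring B is made at an unhindered alkyne carbon, not at a crowded aroyl carbon. A single BBr3 treatment then uncovers all four hydroxyl groups.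

Key step: step 9

Remark: the target has no stereocentre; the C=C geometry of the transient enaminone 19 is left undefined because both isomers cyclise to the same product.

Step 1
Reactants: 1 3-methoxy-5-methylphenol
Product: 2 3-methoxy-5-methylphenyl acetate
Conditions: Ac2O, pyridine, rt
Reagents that add atoms: acetic anhydride, CC(=O)OC(C)=O
Why: Pyridine-promoted O-acylation (esterification) of the phenol installs the acetate that lowers the directing power of this oxygen for step 2 and later serves as the phenol mask.

Step 2
Reactants: 2 3-methoxy-5-methylphenyl acetate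
Product: 3 2-iodo-5-methoxy-3-methylphenyl acetate
Conditions: NIS (1.05 equiv), TFA (0.3 equiv), MeCN, rt
Reagents that add atoms: N-iodosuccinimide, O=C1CCC(=O)N1I
Why: Electrophilic aromatic iodination in which the methoxy group outweighs the weakly donating acetoxy group and sends iodine to its para position, between the acetoxy and methyl groups, as is known for halogenation of 3-methoxyphenyl esters and of 3,5-dimethoxytoluene.

Step 3
Reactants: 4 3,5-dimethoxyphenylacetic acid
Product: 5 2-(2-iodo-3,5-dimethoxyphenyl)acetic acid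
Conditions: NIS (1.0 equiv), TFA (cat.), MeCN, 0 °C to rt
Reagents that add atoms: N-iodosuccinimide, O=C1CCC(=O)N1I
Why: Electrophilic aromatic iodination takes place ortho to the CH2CO2H group and para to one methoxy group and not between the two methoxy groups, the known preference of 3,5-dimethoxytoluene-type rings.

Step 4
Reactants: 5 2-(2-iodo-3,5-dimethoxyphenyl)acetic acid, 6 2,2,6-trimethyl-4H-1,3-dioxin-4-one
Product: 9 6-[3-(2-iodo-3,5-dimethoxyphenyl)-2-oxopropyl]-2,2-dimethyl-4H-1,3-dioxin-4-one, via acid chloride 7 (not isolated), via lithium dienolate 8 (not isolated)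
Conditions: (COCl)2, DMF (cat.), CH2Cl2, rt, then evaporation; 6 (2.5 equiv), LiN(SiMe3)2 (2.5 equiv), THF, −78 °C, then 7 added at −78 °C; 1 M HCl
Reagents that add atoms: none
Why: The acid chloride made in the flask undergoes Claisen-type C-acylation at the γ-carbon of the lithium dienolate of the dioxinone, a second equivalent of dienolate deprotonating the more acidic β-keto product so that it is not acylated again, while the aryl iodide is inert to the amide base at −78 °C.

Step 5
Reactants: 9 6-[3-(2-iodo-3,5-dimethoxyphenyl)-2-oxopropyl]-2,2-dimethyl-4H-1,3-dioxin-4-one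
Product: 11 4-hydroxy-6-(2-iodo-3,5-dimethoxybenzyl)-2H-pyran-2-one, via acylketene 10 (not isolated)
Conditions: toluene, 110 °C
Reagents that add atoms: none
Why: Thermal retro-[4+2] loss of acetone from the dioxinone unmasks an acylketene whose enolised ketone oxygen closes onto the ketene carbon (intramolecular O-acylation) to give the 4-hydroxy-2-pyrone.

Step 6
Reactants: 11 4-hydroxy-6-(2-iodo-3,5-dimethoxybenzyl)-2H-pyran-2-one
Product: 12 4-(benzyloxy)-6-(2-iodo-3,5-dimethoxybenzyl)-2H-pyran-2-one
Conditions: BnOH, PPh3, DIAD, THF, 0 °C to rt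
Reagents that add atoms: benzyl alcohol, OCc1ccccc1
Why: Mitsunobu alkylation of the acidic pyrone hydroxyl with a primary alcohol is selective for O4, and benzyl is preferred to methyl because the methyl ether of a 2-pyrone (a vinylogous ester) is slow to cleave with BBr3 whereas the benzyl ether falls in the same final operation as the aryl methyl ethers.

Step 7
Reactants: 12 4-(benzyloxy)-6-(2-iodo-3,5-dimethoxybenzyl)-2H-pyran-2-one, 13 trimethylsilylacetylene
Product: 14 4-(benzyloxy)-6-{3,5-dimethoxy-2-[(trimethylsilyl)ethynyl]benzyl}-2H-pyran-2-one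
Conditions: PdCl2(PPh3)2 (5 mol%), CuI (10 mol%), Et3N/THF (1:2), 60 °C, sealed tube
Reagents that add atoms: none
Why: Sonogashira coupling of an aryl iodide proceeds even with two ortho substituents, and the silyl cap on the alkyne prevents a second coupling.

Step 8
Reactants: 14 4-(benzyloxy)-6-{3,5-dimethoxy-2-[(trimethylsilyl)ethynyl]benzyl}-2H-pyran-2-one
Product: 15 4-(benzyloxy)-6-(2-ethynyl-3,5-dimethoxybenzyl)-2H-pyran-2-one
Conditions: Bu4NF, AcOH, THF, 0 °C
Reagents that add atoms: none
Why: Fluoride-induced protodesilylation of the alkynylsilane, buffered with acetic acid so that the benzyloxypyrone is neither opened nor transetherified, gives the terminal alkyne, and isolation here removes copper residues that would favour non-carbonylative coupling in step 9.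

Step 9
Reactants: 3 2-iodo-5-methoxy-3-methylphenyl acetate, 15 4-(benzyloxy)-6-(2-ethynyl-3,5-dimethoxybenzyl)-2H-pyran-2-one, 16 carbon monoxide
Product: 20 2-{2,4-dimethoxy-6-[(4-benzyloxy-2-oxo-2H-pyran-6-yl)methyl]phenyl}-7-methoxy-5-methyl-4H-chromen-4-one, via iodophenol 17 (not isolated), via ynone 18 (not isolated), via enaminone 19 (not isolated)
Conditions: Et2NH/DMF (1:3), 40 °C, 1 h; then 15, PdCl2(dppf) (5 mol%), CO (10 bar), 90 °C, no copper
Reagents that add atoms: none
Why: Diethylamine first removes the acetyl group of 3 by aminolysis to give iodophenol 17; oxidative addition of its C–I bond to zerovalent palladium (generated in situ from PdCl2(dppf)), migratory insertion of CO to an aroylpalladium intermediate and copper-free coupling with the deprotonated alkyne 15 then furnish ynone 18, creating C4a–C4 and C4–C3. Conjugate addition of diethylamine converts 18 into enaminone 19, whose amine-bearing carbon is attacked by the ortho phenol oxygen with loss of diethylamine; this addition–elimination forms O1–C2 and closes ring C in the 6-endo mode. The closest known reaction type is the palladium-catalysed carbonylative Sonogashira annulation of o-iodophenols or their acetates with terminal arylacetylenes to flavones. No stereocentre is created. Two selectivities are required: CO insertion before alkynylation, secured by CO pressure, the absence of copper and the slow direct alkynylation of an arylpalladium flanked by two ortho groups, and 6-endo instead of 5-exo closure (aurone), secured by the secondary amine because the enaminone offers only its β-carbon to the phenol. Because ring B is attached through a rod-like alkyne carbon, its two ortho substituents (a methoxy group and the pyronylmethyl group) do not block the union as they would block acyl transfer at an aroyl carbon.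

Step 10
Reactants: 20 2-{2,4-dimethoxy-6-[(4-benzyloxy-2-oxo-2H-pyran-6-yl)methyl]phenyl}-7-methoxy-5-methyl-4H-chromen-4-one
Product: 21 2-{2,4-dihydroxy-6-[(4-hydroxy-2-oxo-2H-pyran-6-yl)methyl]phenyl}-7-hydroxy-5-methyl-4H-chromen-4-one (CNP0309284.0)
Conditions: BBr3 (12 equiv), C6HMe5 (3 equiv), CH2Cl2, −78 °C to rt; then MeOH, H2O
Reagents that add atoms: none
Why: Lewis-acid ether cleavage with BBr3 removes the benzyl group from the pyrone oxygen at low temperature, the benzyl cation being trapped by pentamethylbenzene in a Friedel–Crafts reaction, and then dealkylates the three aryl methyl ethers by bromide attack on the O-methyl groups of their boron complexes, conditions to which the chromone and pyrone rings are stable.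

Compound list
1 | 3-methoxy-5-methylphenol | Cc1cc(O)cc(OC)c1 | starting material
2 | 3-methoxy-5-methylphenyl acetate | CC(=O)Oc1cc(C)cc(OC)c1 | intermediate
3 | 2-iodo-5-methoxy-3-methylphenyl acetate | CC(=O)Oc1cc(OC)cc(C)c1I | intermediate
4 | 3,5-dimethoxyphenylacetic acid | COc1cc(CC(=O)O)cc(OC)c1 | starting material
5 | 2-(2-iodo-3,5-dimethoxyphenyl)acetic acid | COc1cc(OC)c(I)c(CC(=O)O)c1 | intermediate
6 | 2,2,6-trimethyl-4H-1,3-dioxin-4-one | CC1=CC(=O)OC(C)(C)O1 | starting material
7 | 2-(2-iodo-3,5-dimethoxyphenyl)acetyl chloride (not isolated) | COc1cc(OC)c(I)c(CC(Cl)=O)c1 | intermediate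
8 | lithium 2,2-dimethyl-6-methylidene-6H-1,3-dioxin-4-olate, the lithium dienolate of 6 (not isolated) | [Li+].C=C1C=C([O-])OC(C)(C)O1 | intermediate
9 | 6-[3-(2-iodo-3,5-dimethoxyphenyl)-2-oxopropyl]-2,2-dimethyl-4H-1,3-dioxin-4-one | COc1cc(OC)c(I)c(CC(=O)CC2=CC(=O)OC(C)(C)O2)c1 | intermediate
10 | 6-(2-iodo-3,5-dimethoxyphenyl)hex-1-ene-1,3,5-trione, the acylketene (not isolated) | COc1cc(OC)c(I)c(CC(=O)CC(=O)C=C=O)c1 | intermediate
11 | 4-hydroxy-6-(2-iodo-3,5-dimethoxybenzyl)-2H-pyran-2-one | COc1cc(OC)c(I)c(Cc2cc(O)cc(=O)o2)c1 | intermediate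
12 | 4-(benzyloxy)-6-(2-iodo-3,5-dimethoxybenzyl)-2H-pyran-2-one | COc1cc(OC)c(I)c(Cc2cc(OCc3ccccc3)cc(=O)o2)c1 | intermediate
13 | trimethylsilylacetylene | C#C[Si](C)(C)C | starting material
14 | 4-(benzyloxy)-6-{3,5-dimethoxy-2-[(trimethylsilyl)ethynyl]benzyl}-2H-pyran-2-one | COc1cc(OC)c(C#C[Si](C)(C)C)c(Cc2cc(OCc3ccccc3)cc(=O)o2)c1 | intermediate
15 | 4-(benzyloxy)-6-(2-ethynyl-3,5-dimethoxybenzyl)-2H-pyran-2-one | C#Cc1c(OC)cc(OC)cc1Cc1cc(OCc2ccccc2)cc(=O)o1 | intermediate
16 | carbon monoxide | [C-]#[O+] | starting material
17 | 2-iodo-5-methoxy-3-methylphenol (not isolated) | Cc1cc(OC)cc(O)c1I | intermediate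
18 | 3-{2,4-dimethoxy-6-[(4-benzyloxy-2-oxo-2H-pyran-6-yl)methyl]phenyl}-1-(2-hydroxy-4-methoxy-6-methylphenyl)prop-2-yn-1-one (not isolated) | Cc1cc(OC)cc(O)c1C(=O)C#Cc1c(OC)cc(OC)cc1Cc1cc(OCc2ccccc2)cc(=O)o1 | intermediate
19 | 3-(diethylamino)-3-{2,4-dimethoxy-6-[(4-benzyloxy-2-oxo-2H-pyran-6-yl)methyl]phenyl}-1-(2-hydroxy-4-methoxy-6-methylphenyl)prop-2-en-1-one, C=C geometry undefined (not isolated) | CCN(CC)C(=CC(=O)c1c(C)cc(OC)cc1O)c1c(OC)cc(OC)cc1Cc1cc(OCc2ccccc2)cc(=O)o1 | intermediate
20 | 2-{2,4-dimethoxy-6-[(4-benzyloxy-2-oxo-2H-pyran-6-yl)methyl]phenyl}-7-methoxy-5-methyl-4H-chromen-4-one | Cc1cc(OC)cc2oc(-c3c(OC)cc(OC)cc3Cc3cc(OCc4ccccc4)cc(=O)o3)cc(=O)c12 | intermediate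
21 | 2-{2,4-dihydroxy-6-[(4-hydroxy-2-oxo-2H-pyran-6-yl)methyl]phenyl}-7-hydroxy-5-methyl-4H-chromen-4-one | Cc1cc(O)cc2oc(-c3c(O)cc(O)cc3Cc3cc(O)cc(=O)o3)cc(=O)c12 | target

Total step count: 10
Longest linear sequence: 8 steps (4 → 5 → 9 → 11 → 12 → 14 → 15 → 20 → 21, steps 3 to 10)

Steps most likely to fail

1. Step 9. Several processes could divert it:
- alkynylation of the arylpalladium before CO has inserted, which leads on to benzofuran-type cyclisation;
- capture of the aroylpalladium by diethylamine (aminocarbonylation);
- slow turnover at the crowded iodide;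
- conjugate attack of the amine on the benzyloxypyrone during heating.

Fallback (sets out from 15, comes back at 18 and so at 20): the C4 carbonyl is brought in as an acid chloride instead of CO. Purchased 2-hydroxy-4-methoxy-6-methylbenzoic acid (Cc1cc(OC)cc(O)c1C(=O)O, also accessible from methyl orsellinate by 4-O-methylation and saponification) would be acetylated with Ac2O in pyridine to 2-acetoxy-4-methoxy-6-methylbenzoic acid F1. This would be converted with (COCl)2 and catalytic DMF into 2-acetoxy-4-methoxy-6-methylbenzoyl chloride F2. Acyl Sonogashira coupling of F2 with 15 (PdCl2(PPh3)2, CuI, Et3N, THF, rt) should give 3-{2,4-dimethoxy-6-[(4-benzyloxy-2-oxo-2H-pyran-6-yl)methyl]phenyl}-1-(2-acetoxy-4-methoxy-6-methylphenyl)prop-2-yn-1-one F3. Warming F3 with Et2NH in ethanol should remove the acetyl group to give 18, which closes through 19 to 20 in the same flask.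

2. Step 4. Proton transfer from the α-CH2 of the arylacetyl chloride to the dienolate (ketene formation and self-condensation), or acylation at oxygen or at the α-carbon of the dienolate, could consume the material.

Fallback (sets out from 7, comes back at 11): a base-free Mukaiyama-type acylation. Acid chloride 7 would be treated with 1-methoxy-1,3-bis(trimethylsilyloxy)buta-1,3-diene in CH2Cl2 (−78 °C to rt) and worked up with dilute acid to give methyl 6-(2-iodo-3,5-dimethoxyphenyl)-3,5-dioxohexanoate F4. DBU in toluene should then lactonise F4 to 11, so that 9 and 10 are bypassed.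

3. Step 2. Iodination ortho instead of para to the methoxy group (attack at either of the two other free ring positions) or a second iodination could give isomers that are hard to separate.

Fallback (replaces 1 to 3; sets out from the purchased 2-hydroxy-4-methoxy-6-methylbenzoic acid named above and comes back at 17, which enters step 9 directly without the aminolysis stage): the site of iodine is fixed by a carboxyl group. The acid would be alkylated twice with MOMCl and iPr2NEt to methoxymethyl 4-methoxy-2-(methoxymethoxy)-6-methylbenzoate F5. The ester would be saponified (LiOH, THF/H2O) to 4-methoxy-2-(methoxymethoxy)-6-methylbenzoic acid F6. Ipso-iododecarboxylation of this ortho-alkoxy acid (I2, K3PO4, MeCN, 100 °C) should give 2-iodo-5-methoxy-1-(methoxymethoxy)-3-methylbenzene F7, and HCl in methanol should release 17.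

Further compounds
F1 | step 9 | 2-acetoxy-4-methoxy-6-methylbenzoic acid | CC(=O)Oc1cc(OC)cc(C)c1C(=O)O
F2 | step 9 | 2-acetoxy-4-methoxy-6-methylbenzoyl chloride | CC(=O)Oc1cc(OC)cc(C)c1C(Cl)=O
F3 | step 9 | 3-{2,4-dimethoxy-6-[(4-benzyloxy-2-oxo-2H-pyran-6-yl)methyl]phenyl}-1-(2-acetoxy-4-methoxy-6-methylphenyl)prop-2-yn-1-one | CC(=O)Oc1cc(OC)cc(C)c1C(=O)C#Cc1c(OC)cc(OC)cc1Cc1cc(OCc2ccccc2)cc(=O)o1
F4 | step 4 | methyl 6-(2-iodo-3,5-dimethoxyphenyl)-3,5-dioxohexanoate | COC(=O)CC(=O)CC(=O)Cc1cc(OC)cc(OC)c1I
F5 | step 2 | methoxymethyl 4-methoxy-2-(methoxymethoxy)-6-methylbenzoate | COCOC(=O)c1c(C)cc(OC)cc1OCOC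
F6 | step 2 | 4-methoxy-2-(methoxymethoxy)-6-methylbenzoic acid | COCOc1cc(OC)cc(C)c1C(=O)O
F7 | step 2 | 2-iodo-5-methoxy-1-(methoxymethoxy)-3-methylbenzene | COCOc1cc(OC)cc(C)c1I
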